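**Strategy.** Ring B (C5–C6–C7–C8–C9–C10) is grown from a cyclopentenone ring (C5, C6, C8, C9, C10) by inserting C7 between C8 and C6. The step exploits that C8, later the C17-bearing alkene carbon, can be a carbonyl flanked by sp3 C9 and sp2 C6. The precursor is the dibromomethyl carbinol of a bicyclic enone that already holds ring A, the C10 quaternary centre (palladium-catalysed asymmetric allylation) and the C9 side chain with C13 (from (R)-3-methylglutarate). Bromine–lithium exchange gives a β-oxido carbenoid whose 1,2-alkenyl shift enlarges the ring and returns the 8-ketone, from which C5 (hydrogenation), C9 (equilibration) and the C7=C8–C17 allylic acetate (epoxide isomerisation) follow.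

Key step: step 11

Remark: labdane numbering is used for all bicyclic compounds; (R)-t-BuPHOX is assumed to deliver the (R)-ketone 3 (mirror-image ligand, mirror-image ketone), methyl hydrogen (R)-3-methylglutarate 6 is taken as a commercial compound, and centres without a stereo label in a SMILES (C9 in 11–15, C8 in 12 and 17) are epimer mixtures that converge later.

Step 1
Reactants: 1 2,2,6-trimethylcyclohexan-1-one
Product: 2 allyl 2,6,6-trimethylcyclohex-1-en-1-yl carbonate
Conditions: LiN(SiMe3)2, TMEDA, THF, 0 °C; allyl chloroformate, −78 °C to rt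
Reagents that add atoms: allyl chloroformate, C=CCOC(Cl)=O
Why: Enolate O-acylation; the ketone has a single α-hydrogen, so only one enolate can form, and the chloroformate should trap it on oxygen to give the allyl enol carbonate.

Step 2
Reactants: 2 allyl 2,6,6-trimethylcyclohex-1-en-1-yl carbonate
Product: 3 (R)-2-allyl-2,6,6-trimethylcyclohexan-1-one
Conditions: Pd2(dba)3 (cat.), (R)-t-BuPHOX (cat.), THF, 25 °C
Reagents that add atoms: none
Why: Tsuji–Trost-type decarboxylative asymmetric allylic alkylation; zerovalent palladium ionises the carbonate, CO2 is lost, and C–C bond formation within the chiral allylpalladium enolate should set the quaternary centre (later C10) as R.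

Step 3
Reactants: 3 (R)-2-allyl-2,6,6-trimethylcyclohexan-1-one
Product: 4 (R)-2,2,6-trimethyl-6-(2-oxopropyl)cyclohexan-1-one
Conditions: PdCl2 (cat.), Cu(OAc)2 (cat.), O2 (1 atm), DMA–H2O, rt
Reagents that add atoms: water, O
Why: Wacker oxidation; Markovnikov attack of water on the palladium-bound terminal alkene should give the methyl ketone without touching the quaternary centre.

Step 4
Reactants: 4 (R)-2,2,6-trimethyl-6-(2-oxopropyl)cyclohexan-1-one
Product: 5 (R)-4,4,7a-trimethyl-1,4,5,6,7,7a-hexahydro-2H-inden-2-one (ring A fused to a cyclopentenone: C10(CH3)–C9H2–C8(=O)–C6H=C5)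
Conditions: KOH, xylenes, 110 °C, azeotropic removal of water
Reagents that add atoms: none
Why: Intramolecular aldol condensation; the ring ketone has no α-hydrogen, so only the methyl group of the side-chain ketone can attack it, closing the five-membered enone with the stereocentre intact.

Step 5
Reactants: 6 methyl hydrogen (R)-3-methylglutarate
Product: 7 methyl (R)-5-hydroxy-3-methylpentanoate
Conditions: BH3·SMe2, THF, 0 °C to rt; then H2O
Reagents that add atoms: none
Why: Chemoselective borane reduction of a carboxylic acid in the presence of an ester; this differentiates the two ends of the glutarate and leaves the stereocentre (later C13) untouched.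

Step 6
Reactants: 7 methyl (R)-5-hydroxy-3-methylpentanoate
Product: 8 methyl (R)-5-(benzyloxy)-3-methylpentanoate
Conditions: benzyl 2,2,2-trichloroacetimidate, TfOH (cat.), CH2Cl2–cyclohexane, 0 °C to rt
Reagents that add atoms: benzyl 2,2,2-trichloroacetimidate, N=C(OCc1ccccc1)C(Cl)(Cl)Cl
Why: Acid-catalysed O-benzylation with a trichloroacetimidate; it avoids the basic conditions that would lactonise the 5-hydroxy ester.

Step 7
Reactants: 8 methyl (R)-5-(benzyloxy)-3-methylpentanoate
Product: 9 (S)-5-(benzyloxy)-3-methylpentan-1-ol
Conditions: LiAlH4, THF, 0 °C; aqueous work-up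
Reagents that add atoms: none
Why: Hydride reduction of the ester to the primary alcohol; the benzyl ether and the stereocentre are inert.

Step 8
Reactants: 9 (S)-5-(benzyloxy)-3-methylpentan-1-ol
Product: 10 (R)-5-(benzyloxy)-1-iodo-3-methylpentane
Conditions: I2, PPh3, imidazole, CH2Cl2, 0 °C to rt
Reagents that add atoms: iodine, II
Why: Appel-type iodination; SN2 displacement of the oxyphosphonium group at the primary carbon, remote from the stereocentre.

Step 9
Reactants: 5 (R)-4,4,7a-trimethyl-1,4,5,6,7,7a-hexahydro-2H-inden-2-one; 10 (R)-5-(benzyloxy)-1-iodo-3-methylpentane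
Product: 11 (10R,13S)-enone 5 carrying the 5-(benzyloxy)-3-methylpentyl chain on C9 (C9 epimers)
Conditions: LDA, THF, −78 °C; then 10, DMPU, −78 to 0 °C
Reagents that add atoms: none
Why: Kinetic enolate alkylation; C9 is the only enolisable carbon of the enone (no γ-hydrogen), and its configuration is left open because it is equilibrated at the 8-ketone stage.

Step 10
Reactants: 11 (10R,13S)-enone carrying the side chain on C9
Product: 12 dibromomethyl carbinol of 11 (C8 bears OH and CHBr2; C5=C6 retained)
Conditions: CH2Br2, LiTMP, THF, −78 °C; then 11; H2O quench at −78 °C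
Reagents that add atoms: dibromomethane, BrCBr
Why: 1,2-Addition of a halomethyl carbenoid (dibromomethyllithium) to the ketone; the fully substituted β-carbon C5 blocks conjugate attack, and the new carbinol centre is destroyed in step 11.

Step 11
Reactants: 12 dibromomethyl carbinol of 11
Product: 15 (10R,13S)-15-benzyloxy-17-norlabd-5-en-8-one (C9 epimers), via lithium β-oxido carbenoid 13 (not isolated), via lithium dienolate 14 (not isolated)
Conditions: n-BuLi (2.2 equiv), THF, −95 to 0 °C; then H2O
Reagents that add atoms: none
Why: Deprotonation of the hydroxyl and bromine–lithium exchange give the β-oxido carbenoid 13, in which the alkoxide pushes a ring substituent of C8 onto the electron-poor carbenoid carbon as bromide leaves, so that C7 is inserted into a ring bond and the lithium dienolate 14 results; aqueous quench should protonate it at C7 to the β,γ-enone 15. The closest known reaction type is the ring enlargement of cyclic ketones through β-oxido carbenoids, a semipinacol-type 1,2-shift akin to the Tiffeneau–Demjanov rearrangement. No ring is closed by cyclisation: ring B (C5–C6–C7–C8–C9–C10) arises from the cyclopentene ring (C5, C6, C8, C9, C10) by a one-atom ring expansion. No stereocentre is created; C10 and C13 are untouched, C9 stays epimerisable next to the carbonyl and C5 stays sp2 for step 12. The selectivity needed is migration of the alkenyl carbon C6 and not of the alkyl carbon C9; it should be secured by the higher migratory aptitude of an sp2 carbon toward the carbenoid centre and by the congestion of C9, a methine between the side chain and the quaternary C10.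

Step 12
Reactants: 15 (10R,13S)-15-benzyloxy-17-norlabd-5-en-8-one
Product: 16 (5S,9R,10S,13S)-15-hydroxy-17-norlabdan-8-one
Conditions: H2 (5 bar), Pd/C, EtOAc–AcOH, rt; filter; NaOMe (cat.), MeOH, rt
Reagents that add atoms: none
Why: Heterogeneous catalytic hydrogenation should add hydrogen to C5=C6 from the α face, anti to the axial C10 methyl group, to give the trans-fused decalin (5α-H), and it cleaves the benzyl ether by hydrogenolysis; methoxide then equilibrates C9 through the enolate to the equatorial 9β side chain (9α-H).

Step 13
Reactants: 16 (5S,9R,10S,13S)-15-hydroxy-17-norlabdan-8-one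
Product: 17 (13S)-8,17-epoxylabdan-15-ol (spiro-oxirane on C8, either C8 configuration)
Conditions: Me3S+ I−, KOtBu (excess), DMSO–THF, 0 °C to rt
Reagents that add atoms: trimethylsulfonium iodide, C[S+](C)C.[I-]
Why: Corey–Chaykovsky epoxidation; the sulfonium ylide adds to the C8 ketone and closes the oxirane that carries C17, either C8 epimer serves because C8 becomes sp2 in step 14, and the basic medium keeps C9 at its equatorial equilibrium.

Step 14
Reactants: 17 (13S)-8,17-epoxylabdan-15-ol
Product: 18 (5S,9R,10S,13S)-labd-7-ene-15,17-diol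
Conditions: Al(Oi-Pr)3 (excess), toluene, 110 °C; aqueous work-up
Reagents that add atoms: none
Why: Aluminium-alkoxide-promoted isomerisation of an epoxide to an allylic alcohol (syn β-elimination within the aluminium–oxirane complex); the proton should be taken from the unhindered C7 methylene and not from the hindered C9 methine, opening the oxirane at C8 to the C7=C8 alkene with C17–OH.

Step 15
Reactants: 18 (5S,9R,10S,13S)-labd-7-ene-15,17-diol
Product: 19 (5S,9R,10S,13S)-labd-7-ene-15,17-diyl diacetate (target)
Conditions: Ac2O, pyridine, DMAP (cat.), CH2Cl2, rt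
Reagents that add atoms: acetic anhydride, CC(=O)OC(C)=O
Why: DMAP-catalysed acylation of both primary alcohols (C15 and allylic C17); no stereocentre is affected.

**Compound list**

1 | 2,2,6-trimethylcyclohexan-1-one (racemic) | CC1CCCC(C)(C)C1=O | starting material
2 | allyl 2,6,6-trimethylcyclohex-1-en-1-yl carbonate | C=CCOC(=O)OC1=C(C)CCCC1(C)C | intermediate
3 | (R)-2-allyl-2,6,6-trimethylcyclohexan-1-one | C=CC[C@@]1(C)CCCC(C)(C)C1=O | intermediate
4 | (R)-2,2,6-trimethyl-6-(2-oxopropyl)cyclohexan-1-one | CC(=O)C[C@@]1(C)CCCC(C)(C)C1=O | intermediate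
5 | (R)-4,4,7a-trimethyl-1,4,5,6,7,7a-hexahydro-2H-inden-2-one | O=C1C[C@@]2(C)CCCC(C)(C)C2=C1 | intermediate
6 | methyl hydrogen (R)-3-methylglutarate, (R)-5-methoxy-3-methyl-5-oxopentanoic acid | OC(=O)C[C@@H](C)CC(=O)OC | starting material
7 | methyl (R)-5-hydroxy-3-methylpentanoate | OCC[C@@H](C)CC(=O)OC | intermediate
8 | methyl (R)-5-(benzyloxy)-3-methylpentanoate | c1ccccc1COCC[C@@H](C)CC(=O)OC | intermediate
9 | (S)-5-(benzyloxy)-3-methylpentan-1-ol | c1ccccc1COCC[C@@H](C)CCO | intermediate
10 | (R)-5-(benzyloxy)-1-iodo-3-methylpentane | c1ccccc1COCC[C@@H](C)CCI | intermediate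
11 | (7aR)-1-[(3S)-5-(benzyloxy)-3-methylpentyl]-4,4,7a-trimethyl-1,4,5,6,7,7a-hexahydro-2H-inden-2-one (C1 = labdane C9, both epimers) | c1ccccc1COCC[C@@H](C)CCC1C(=O)C=C2C(C)(C)CCC[C@]12C | intermediate
12 | (7aR)-1-[(3S)-5-(benzyloxy)-3-methylpentyl]-2-(dibromomethyl)-4,4,7a-trimethyl-2,4,5,6,7,7a-hexahydro-1H-inden-2-ol (diastereomer mixture) | c1ccccc1COCC[C@@H](C)CCC1C(O)(C(Br)Br)C=C2C(C)(C)CCC[C@]12C | intermediate
13 | lithium β-oxido carbenoid: lithium alkoxide of 12 with CH(Li)Br on C8 | c1ccccc1COCC[C@@H](C)CCC1C(O[Li])(C([Li])Br)C=C2C(C)(C)CCC[C@]12C | intermediate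
14 | lithium dienolate of 15 (C8(OLi)=C7–C6=C5) | c1ccccc1COCC[C@@H](C)CCC1C(O[Li])=CC=C2C(C)(C)CCC[C@]12C | intermediate
15 | (10R,13S)-15-benzyloxy-17-norlabd-5-en-8-one, (8aR)-1-[(3S)-5-(benzyloxy)-3-methylpentyl]-5,5,8a-trimethyl-3,5,6,7,8,8a-hexahydronaphthalen-2(1H)-one (C9 epimers) | c1ccccc1COCC[C@@H](C)CCC1C(=O)CC=C2C(C)(C)CCC[C@]12C | intermediate
16 | (5S,9R,10S,13S)-15-hydroxy-17-norlabdan-8-one | OCC[C@@H](C)CC[C@H]1C(=O)CC[C@H]2C(C)(C)CCC[C@]12C | intermediate
17 | (13S)-8,17-epoxylabdan-15-ol (C8 epimers) | OCC[C@@H](C)CC[C@H]1C3(CO3)CC[C@H]2C(C)(C)CCC[C@]12C | intermediate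
18 | (5S,9R,10S,13S)-labd-7-ene-15,17-diol | OCC[C@@H](C)CC[C@H]1C(CO)=CC[C@H]2C(C)(C)CCC[C@]12C | intermediate
19 | (5S,9R,10S,13S)-labd-7-ene-15,17-diyl diacetate | CC(=O)OCC[C@@H](C)CC[C@H]1C(COC(C)=O)=CC[C@H]2C(C)(C)CCC[C@]12C | target

**Step count.** Total: 15 steps. Longest linear sequence: 11 steps (steps 1–4 and 9–15); the side-chain iodide takes 4 steps (5–8).

**Steps most likely to fail**

Step 11 (key step). The 1,2-shift may take the wrong course, with the sp3 carbon C9 migrating in place of the alkenyl carbon C6 (placing the new carbon between C8 and C9), or the carbenoid may collapse by oxirane closure before it rearranges. The fallback fixes the insertion site by construction and sets out from 11. RhCl(PPh3)3-catalysed 1,4-hydrosilylation with Et3SiH gives the triethylsilyl enol ether F1 (enol double bond C8=C6, hydride delivered to C5 anti to the C10 methyl group). Et2Zn/CH2I2 cyclopropanation gives the siloxycyclopropane F2. FeCl3 in DMF oxidises it to an alkoxy radical that cleaves the internal C8–C6 bond and takes up chlorine, giving the β-chloro ketone F3. NaOAc in MeOH eliminates HCl to the enone F4. Hydrogenation and hydrogenolysis under the conditions of step 12 come back to the route at 16.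

Step 12. Hydrogen may be delivered to C5 with poor facial selectivity (cis-fused decalin), or the double bond may move into conjugation on the catalyst before it is reduced, so that C5 is set without control. The fallback sets C5 through a radical and sets out from 15. Hydrogen-atom-transfer hydrogenation (Mn(dpm)3 cat., PhSiH3, t-BuOOH, i-PrOH) generates the tertiary C5 radical, which should take up hydrogen axially. After methoxide equilibration of C9 this gives the trans-fused benzyl ether ketone F5. Hydrogenolysis (H2, Pd/C, EtOH) comes back to the route at 16.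

Step 9. Alkylation of the enolate at C9, a neopentyl-type carbon next to the quaternary C10, may be slow, so that proton transfer, O-alkylation and elimination of the iodide compete. The fallback replaces SN2 alkylation by carbonyl addition and sets out from 5 and 8. Ester 8 is reduced (i-Bu2AlH, −78 °C) to the aldehyde F6. The lithium enolate of 5 adds to it to give the aldol F7. Acid-catalysed dehydration (TsOH, benzene, reflux) gives the cross-conjugated dienone F8. [(Ph3P)CuH]6 should reduce only the exocyclic enone carbon C11, because the ring β-carbon C5 is fully substituted, and this comes back to the route at 11.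

**Further compounds**

F1 | step 11 | triethylsilyl enol ether of the 5α-H ketone derived from 11 (C8(OSiEt3)=C6) | c1ccccc1COCC[C@@H](C)CCC1C(O[Si](CC)(CC)CC)=C[C@H]2C(C)(C)CCC[C@]12C
F2 | step 11 | siloxycyclopropane from F1 (new CH2 = C7 bridging C8 and C6) | c1ccccc1COCC[C@@H](C)CCC1C3(O[Si](CC)(CC)CC)CC3[C@H]2C(C)(C)CCC[C@]12C
F3 | step 11 | 15-benzyloxy-6-chloro-17-norlabdan-8-one | c1ccccc1COCC[C@@H](C)CCC1C(=O)CC(Cl)[C@H]2C(C)(C)CCC[C@]12C
F4 | step 11 | 15-benzyloxy-17-norlabd-6-en-8-one | c1ccccc1COCC[C@@H](C)CCC1C(=O)C=C[C@H]2C(C)(C)CCC[C@]12C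
F5 | step 12 | 15-benzyloxy-17-norlabdan-8-one | c1ccccc1COCC[C@@H](C)CC[C@H]1C(=O)CC[C@H]2C(C)(C)CCC[C@]12C
F6 | step 9 | (R)-5-(benzyloxy)-3-methylpentanal | c1ccccc1COCC[C@@H](C)CC=O
F7 | step 9 | aldol adduct of 5 (at C9) with F6 | c1ccccc1COCC[C@@H](C)CC(O)C1C(=O)C=C2C(C)(C)CCC[C@]12C
F8 | step 9 | cross-conjugated dienone with exocyclic C9=C11 double bond | c1ccccc1COCC[C@@H](C)CC=C1C(=O)C=C2C(C)(C)CCC[C@]12C
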